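**Plan** (ring: O1, C2(=O), C3=C4, C5(O-acyl), C6; arm C7=C8–C9O2H; side chain C1′–C12′)
1. Retrosynthetic cuts: the C5 ester (pyranol 12 + acid 25); the lactone O1–C2, with C2 read as a vinyl CH whose extra CH2 is excised later; then C2–C3 and C4–C5 together, giving the C5 aldehyde and two acetylene molecules; C7=C8, C2′=C3′ and C4′=C5′ by Wittig reactions; C9′–C10′ by epoxide opening.
2. Enabling feature: ring atoms C3=C4 are an unsubstituted cis-CH=CH unit between the carbinol carbon C5 (next to oxygenated C6) and the sp2 carbon C2. This is the (Z)-dienyl carbinol pattern formed when a rhodacyclopentadiene from two acetylenes inserts an α-alkoxy aldehyde.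
3. Forward order: key coupling (step 1); O5 silylation, acetonide removal, C7 oxidation/Wittig; terminal CH2 excised so that O6 closes the six-membered ring as lactol, then lactone (steps 5 and 6); side chain built linearly (steps 8–15); esterification and global deprotection last.
4. Stereochemistry: C6 is bought (aldehyde 1); C5 is set in step 1 by the chiral rhodium catalyst; the ring olefin is Z from the rhodacycle; C6′ comes from (R)-citronellene and C11′ from (S)-propylene oxide; all E olefins come from stabilised ylides.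

Key step: step 1

Remark on the chemistry (assumption): (S)-MeO-BIPHEP is taken to be the ligand antipode whose rhodium catalyst attacks the Si face of aldehyde 1 (syn, 5S adduct). If the sense is the opposite, the (R)-ligand is used and nothing else changes.

**Step 1**
Reactants: 1 (4S)-2,2-dimethyl-1,3-dioxolane-4-carbaldehyde; 2 acetylene (two molecules are incorporated)
Product: 3 (1S,2Z)-1-[(4S)-2,2-dimethyl-1,3-dioxolan-4-yl]penta-2,4-dien-1-ol
Conditions: [Rh(cod)2][B(3,5-(CF3)2C6H3)4] (5 mol %), (S)-MeO-BIPHEP (5 mol %), Ph3CCO2H (7.5 mol %), Na2SO4, C2H2/H2 (1:1, 1 atm), ClCH2CH2Cl, 25–40 °C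
Reagents that add atoms: none
Why: Cationic monovalent rhodium couples two acetylene molecules oxidatively to a rhodacyclopentadiene of trivalent rhodium (this makes the C2–C3 bond, a union of two alkyne carbons of like polarity), the C=O of 1 inserts into a Rh–C bond (this makes the C4–C5 bond), and acid-assisted hydrogenolysis of the oxarhodacycle with H2 releases the dienyl carbinol and the catalyst. The closest known reaction type is the rhodium-catalysed hydrogen-mediated reductive coupling of acetylene with aldehydes (carbonyl (Z)-butadienylation), which has precedent on α-alkoxy aldehydes of the glyceraldehyde acetonide type. No ring of the target is closed here; the transient five- and seven-membered rhodacycles fix the cis geometry of C3=C4, which later allows O6 to reach C2 in a 6-exo-trig lactol closure. The new stereocentre C5 is controlled by the chiral bisphosphine on rhodium (catalyst-directed Si-face attack), next to the bought C6 centre, which is not touched. The step needs coupling to win over plain hydrogenation of acetylene, aldehyde or product diene, which should hold because H2 is activated only at the oxarhodacycle stage, and it needs the α-centre of 1 to survive, which the neutral to weakly acidic medium should allow.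

**Step 2**
Reactants: 3 (1S,2Z)-1-[(4S)-2,2-dimethyl-1,3-dioxolan-4-yl]penta-2,4-dien-1-ol
Product: 4 tert-butyl{[(1S,2Z)-1-[(4S)-2,2-dimethyl-1,3-dioxolan-4-yl]penta-2,4-dien-1-yl]oxy}dimethylsilane
Conditions: TBSCl, imidazole, DMF, 0 °C → rt
Reagents that add atoms: tert-butyl(chloro)dimethylsilane CC(C)(C)[Si](C)(C)Cl
Why: Standard silylation of a secondary alcohol; blocking O5 ensures that only O6 can later close onto C2, giving the six-membered and not the five-membered ring.

**Step 3**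
Reactants: 4 tert-butyl{[(1S,2Z)-1-[(4S)-2,2-dimethyl-1,3-dioxolan-4-yl]penta-2,4-dien-1-yl]oxy}dimethylsilane
Product: 5 (2S,3S,4Z)-3-{[tert-butyl(dimethyl)silyl]oxy}hepta-4,6-diene-1,2-diol
Conditions: CuCl2·2H2O, MeCN, 0 °C
Reagents that add atoms: none
Why: Mild Lewis-acid hydrolysis of a terminal isopropylidene acetal is a known selective deprotection that should leave the secondary silyl ether and the acid-sensitive dienyl system intact.

**Step 4**
Reactants: 5 (2S,3S,4Z)-3-{[tert-butyl(dimethyl)silyl]oxy}hepta-4,6-diene-1,2-diol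
Product: 7 tert-butyl (2E,4S,5S,6Z)-5-{[tert-butyl(dimethyl)silyl]oxy}-4-hydroxynona-2,6,8-trienoate, via hydroxy aldehyde 6 (not isolated)
Conditions: TEMPO (cat.), PhI(OAc)2, CH2Cl2, rt; then Ph3P=CHCO2tBu, rt
Reagents that add atoms: tert-butyl (triphenylphosphoranylidene)acetate CC(C)(C)OC(=O)C=P(c1ccccc1)(c1ccccc1)c1ccccc1
Why: TEMPO/PhI(OAc)2 oxidises the primary hydroxyl of a 1,2-diol selectively, and the labile α-hydroxy aldehyde is trapped at once by the stabilised ylide (one-pot oxidation–Wittig reaction), which should give the E enoate without touching C6.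

**Step 5**
Reactants: 7 tert-butyl (2E,4S,5S,6Z)-5-{[tert-butyl(dimethyl)silyl]oxy}-4-hydroxynona-2,6,8-trienoate
Product: 10 tert-butyl (2E)-3-[(2S,3S)-3-{[tert-butyl(dimethyl)silyl]oxy}-6-hydroxy-3,6-dihydro-2H-pyran-2-yl]prop-2-enoate, via triol 8 (not isolated), via hydroxy enal 9 (not isolated)
Conditions: OsO4 (cat.), (DHQD)2PHAL (cat.), NMO, acetone/H2O, 0 °C; then NaIO4, THF/pH 7 buffer, 0 °C → rt
Reagents that add atoms: osmium tetroxide O=[Os](=O)(=O)=O; 4-methylmorpholine N-oxide C[N+]1([O-])CCOCC1 (terminal oxidant)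
Why: Ligand-accelerated Upjohn dihydroxylation should select the monosubstituted terminal olefin (the cis olefin is hindered by the allylic silyl ether and fits the ligand poorly, the enoate is electron-poor); periodate then cleaves the only free 1,2-diol and the Z enal is trapped by O6 as the six-membered lactol.

**Step 6**
Reactants: 10 tert-butyl (2E)-3-[(2S,3S)-3-{[tert-butyl(dimethyl)silyl]oxy}-6-hydroxy-3,6-dihydro-2H-pyran-2-yl]prop-2-enoate
Product: 11 tert-butyl (2E)-3-[(2S,3S)-3-{[tert-butyl(dimethyl)silyl]oxy}-6-oxo-3,6-dihydro-2H-pyran-2-yl]prop-2-enoate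
Conditions: MnO2 (activated, excess), CH2Cl2, rt
Reagents that add atoms: none
Why: Allylic lactols are oxidised to α,β-unsaturated δ-lactones by activated MnO2, which should not affect the silyl ether, the enoate or the stereocentres.

**Step 7**
Reactants: 11 tert-butyl (2E)-3-[(2S,3S)-3-{[tert-butyl(dimethyl)silyl]oxy}-6-oxo-3,6-dihydro-2H-pyran-2-yl]prop-2-enoate
Product: 12 tert-butyl (2E)-3-[(2S,3S)-3-hydroxy-6-oxo-3,6-dihydro-2H-pyran-2-yl]prop-2-enoate
Conditions: HF·pyridine, pyridine/THF, 0 °C → rt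
Reagents that add atoms: none
Why: Buffered HF·pyridine cleaves the secondary silyl ether without base, so ring contraction to a butenolide and β-elimination should be avoided and the tert-butyl ester should survive.

**Step 8**
Reactants: 13 (3R)-3,7-dimethylocta-1,6-diene
Product: 15 (4R)-4-methylhex-5-en-1-ol, via ozonide 14 (not isolated)
Conditions: O3 (1 equiv), CH2Cl2, −78 °C; then NaBH4, MeOH, −78 → 0 °C
Reagents that add atoms: ozone O=[O+][O-]
Why: Ozone attacks the electron-rich trisubstituted olefin much faster than the monosubstituted one, so one equivalent should cleave it selectively, and borohydride reduces the ozonide to the primary alcohol (ozonolysis with reductive work-up); the stereocentre is not involved.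

**Step 9**
Reactants: 15 (4R)-4-methylhex-5-en-1-ol
Product: 16 (3R)-6-bromo-3-methylhex-1-ene
Conditions: CBr4, PPh3, CH2Cl2, 0 °C
Reagents that add atoms: carbon tetrabromide BrC(Br)(Br)Br
Why: Appel reaction of a primary alcohol; neutral conditions leave the olefin and the remote stereocentre untouched.

**Step 10**
Reactants: 16 (3R)-6-bromo-3-methylhex-1-ene; 17 (2S)-2-methyloxirane
Product: 19 (2S,7R)-7-methylnon-8-en-2-ol, via Grignard reagent 18 (not isolated)
Conditions: Mg, THF, rt; then CuI (10 mol %), 17, THF, −30 → 0 °C; aq. NH4Cl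
Reagents that add atoms: none
Why: Copper-catalysed opening of a terminal epoxide by a primary Grignard reagent occurs at the CH2 terminus, so the (S) centre of 17 is carried over unchanged as C11′.

**Step 11**
Reactants: 19 (2S,7R)-7-methylnon-8-en-2-ol
Product: 20 tert-butyl(dimethyl){[(2S,7R)-7-methylnon-8-en-2-yl]oxy}silane
Conditions: TBSCl, imidazole, DMF, rt
Reagents that add atoms: tert-butyl(chloro)dimethylsilane CC(C)(C)[Si](C)(C)Cl
Why: Standard silylation; the ether masks O11′ through the olefinations and the later esterification.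

**Step 12**
Reactants: 20 tert-butyl(dimethyl){[(2S,7R)-7-methylnon-8-en-2-yl]oxy}silane
Product: 22 (2R,7S)-7-{[tert-butyl(dimethyl)silyl]oxy}-2-methyloctanal, via ozonide 21 (not isolated)
Conditions: O3, CH2Cl2, −78 °C; then PPh3, −78 °C → rt
Reagents that add atoms: ozone O=[O+][O-]
Why: Ozonolysis of the terminal olefin with neutral phosphine reduction should give the α-methyl aldehyde without epimerisation of the C6′ centre.

**Step 13**
Reactants: 22 (2R,7S)-7-{[tert-butyl(dimethyl)silyl]oxy}-2-methyloctanal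
Product: 23 (2E,4R,9S)-9-{[tert-butyl(dimethyl)silyl]oxy}-2,4-dimethyldec-2-enal
Conditions: Ph3P=C(CH3)CHO, toluene, 90 °C
Reagents that add atoms: 2-(triphenylphosphoranylidene)propanal CC(C=O)=P(c1ccccc1)(c1ccccc1)c1ccccc1
Why: Wittig reaction with the formyl-stabilised ylide should give the E trisubstituted enal, and the hindered product enal reacts more slowly than 22, so a single homologation is expected.

**Step 14**
Reactants: 23 (2E,4R,9S)-9-{[tert-butyl(dimethyl)silyl]oxy}-2,4-dimethyldec-2-enal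
Product: 24 ethyl (2E,4E,6R,11S)-11-{[tert-butyl(dimethyl)silyl]oxy}-4,6-dimethyldodeca-2,4-dienoate
Conditions: Ph3P=CHCO2Et, CH2Cl2, rt → 40 °C
Reagents that add atoms: ethyl (triphenylphosphoranylidene)acetate CCOC(=O)C=P(c1ccccc1)(c1ccccc1)c1ccccc1
Why: Wittig reaction of an enal with an ester-stabilised ylide should be E-selective and non-basic enough to keep the C6′ centre.

**Step 15**
Reactants: 24 ethyl (2E,4E,6R,11S)-11-{[tert-butyl(dimethyl)silyl]oxy}-4,6-dimethyldodeca-2,4-dienoate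
Product: 25 (2E,4E,6R,11S)-11-{[tert-butyl(dimethyl)silyl]oxy}-4,6-dimethyldodeca-2,4-dienoic acid
Conditions: LiOH, THF/MeOH/H2O, rt; then 1 M HCl to pH 3, 0 °C
Reagents that add atoms: lithium hydroxide [Li+].[OH-]
Why: Saponification of an ethyl dienoate; the secondary silyl ether is stable to aqueous hydroxide and to brief cold acidification.

**Step 16**
Reactants: 12 tert-butyl (2E)-3-[(2S,3S)-3-hydroxy-6-oxo-3,6-dihydro-2H-pyran-2-yl]prop-2-enoate; 25 (2E,4E,6R,11S)-11-{[tert-butyl(dimethyl)silyl]oxy}-4,6-dimethyldodeca-2,4-dienoic acid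
Product: 27 tert-butyl (2E)-3-[(2S,3S)-3-{[(2E,4E,6R,11S)-11-{[tert-butyl(dimethyl)silyl]oxy}-4,6-dimethyldodeca-2,4-dienoyl]oxy}-6-oxo-3,6-dihydro-2H-pyran-2-yl]prop-2-enoate, via mixed anhydride 26 (not isolated)
Conditions: 25, 2,4,6-Cl3C6H2COCl, Et3N, toluene, rt; then 12, DMAP, toluene, 0 °C → rt
Reagents that add atoms: none
Why: Yamaguchi esterification acylates O5 at the dienoyl carbonyl of the mixed anhydride with retention at C5, a coupling type with close precedent on 5-hydroxy-5,6-dihydropyran-2-ones.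

**Step 17**
Reactants: 27 tert-butyl (2E)-3-[(2S,3S)-3-{[(2E,4E,6R,11S)-11-{[tert-butyl(dimethyl)silyl]oxy}-4,6-dimethyldodeca-2,4-dienoyl]oxy}-6-oxo-3,6-dihydro-2H-pyran-2-yl]prop-2-enoate
Product: 28 (2E)-3-[(2S,3S)-3-{[(2E,4E,6R,11S)-11-hydroxy-4,6-dimethyldodeca-2,4-dienoyl]oxy}-6-oxo-3,6-dihydro-2H-pyran-2-yl]prop-2-enoic acid
Conditions: TFA/CH2Cl2/H2O (10:10:1), 0 °C → rt; toluene co-evaporation, then MeOH/pH 7 buffer
Reagents that add atoms: none
Why: Acidolysis removes the tert-butyl ester (via the tert-butyl cation) and the secondary silyl ether in one operation, while lactone, allylic ester and olefins should be stable to acid; any trifluoroacetate formed on O11′ is cleaved in the buffered methanol work-up.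

**Compound list**
1 | (4S)-2,2-dimethyl-1,3-dioxolane-4-carbaldehyde | O=C[C@@H]1COC(C)(C)O1 | starting material
2 | acetylene | C#C | starting material
3 | (1S,2Z)-1-[(4S)-2,2-dimethyl-1,3-dioxolan-4-yl]penta-2,4-dien-1-ol | C=C/C=C\[C@H](O)[C@@H]1COC(C)(C)O1 | intermediate
4 | tert-butyl{[(1S,2Z)-1-[(4S)-2,2-dimethyl-1,3-dioxolan-4-yl]penta-2,4-dien-1-yl]oxy}dimethylsilane | C=C/C=C\[C@H](O[Si](C)(C)C(C)(C)C)[C@@H]1COC(C)(C)O1 | intermediate
5 | (2S,3S,4Z)-3-{[tert-butyl(dimethyl)silyl]oxy}hepta-4,6-diene-1,2-diol | C=C/C=C\[C@H](O[Si](C)(C)C(C)(C)C)[C@@H](O)CO | intermediate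
6 | (2R,3S,4Z)-3-{[tert-butyl(dimethyl)silyl]oxy}-2-hydroxyhepta-4,6-dienal | C=C/C=C\[C@H](O[Si](C)(C)C(C)(C)C)[C@@H](O)C=O | intermediate
7 | tert-butyl (2E,4S,5S,6Z)-5-{[tert-butyl(dimethyl)silyl]oxy}-4-hydroxynona-2,6,8-trienoate | C=C/C=C\[C@H](O[Si](C)(C)C(C)(C)C)[C@@H](O)/C=C/C(=O)OC(C)(C)C | intermediate
8 | tert-butyl (2E,4S,5S,6Z)-5-{[tert-butyl(dimethyl)silyl]oxy}-4,8,9-trihydroxynona-2,6-dienoate (C8 epimers) | OCC(O)/C=C\[C@H](O[Si](C)(C)C(C)(C)C)[C@@H](O)/C=C/C(=O)OC(C)(C)C | intermediate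
9 | tert-butyl (2E,4S,5S,6Z)-5-{[tert-butyl(dimethyl)silyl]oxy}-4-hydroxy-8-oxoocta-2,6-dienoate | O=C/C=C\[C@H](O[Si](C)(C)C(C)(C)C)[C@@H](O)/C=C/C(=O)OC(C)(C)C | intermediate
10 | tert-butyl (2E)-3-[(2S,3S)-3-{[tert-butyl(dimethyl)silyl]oxy}-6-hydroxy-3,6-dihydro-2H-pyran-2-yl]prop-2-enoate (anomers) | CC(C)(C)[Si](C)(C)O[C@H]1C=CC(O)O[C@H]1/C=C/C(=O)OC(C)(C)C | intermediate
11 | tert-butyl (2E)-3-[(2S,3S)-3-{[tert-butyl(dimethyl)silyl]oxy}-6-oxo-3,6-dihydro-2H-pyran-2-yl]prop-2-enoate | CC(C)(C)[Si](C)(C)O[C@H]1C=CC(=O)O[C@H]1/C=C/C(=O)OC(C)(C)C | intermediate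
12 | tert-butyl (2E)-3-[(2S,3S)-3-hydroxy-6-oxo-3,6-dihydro-2H-pyran-2-yl]prop-2-enoate | O[C@H]1C=CC(=O)O[C@H]1/C=C/C(=O)OC(C)(C)C | intermediate
13 | (3R)-3,7-dimethylocta-1,6-diene ((R)-β-citronellene) | C=C[C@H](C)CCC=C(C)C | starting material
14 | 3,3-dimethyl-5-[(3R)-3-methylpent-4-en-1-yl]-1,2,4-trioxolane | C=C[C@H](C)CCC1OC(C)(C)OO1 | intermediate
15 | (4R)-4-methylhex-5-en-1-ol | C=C[C@H](C)CCCO | intermediate
16 | (3R)-6-bromo-3-methylhex-1-ene | C=C[C@H](C)CCCBr | intermediate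
17 | (2S)-2-methyloxirane ((S)-propylene oxide) | C[C@H]1CO1 | starting material
18 | [(4R)-4-methylhex-5-en-1-yl]magnesium bromide | C=C[C@H](C)CCC[Mg]Br | intermediate
19 | (2S,7R)-7-methylnon-8-en-2-ol | C=C[C@H](C)CCCC[C@H](C)O | intermediate
20 | tert-butyl(dimethyl){[(2S,7R)-7-methylnon-8-en-2-yl]oxy}silane | C=C[C@H](C)CCCC[C@H](C)O[Si](C)(C)C(C)(C)C | intermediate
21 | tert-butyl(dimethyl){[(2S,7R)-7-(1,2,4-trioxolan-3-yl)octan-2-yl]oxy}silane | C1OC(OO1)[C@H](C)CCCC[C@H](C)O[Si](C)(C)C(C)(C)C | intermediate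
22 | (2R,7S)-7-{[tert-butyl(dimethyl)silyl]oxy}-2-methyloctanal | O=C[C@H](C)CCCC[C@H](C)O[Si](C)(C)C(C)(C)C | intermediate
23 | (2E,4R,9S)-9-{[tert-butyl(dimethyl)silyl]oxy}-2,4-dimethyldec-2-enal | O=C/C(C)=C/[C@H](C)CCCC[C@H](C)O[Si](C)(C)C(C)(C)C | intermediate
24 | ethyl (2E,4E,6R,11S)-11-{[tert-butyl(dimethyl)silyl]oxy}-4,6-dimethyldodeca-2,4-dienoate | CCOC(=O)/C=C/C(C)=C/[C@H](C)CCCC[C@H](C)O[Si](C)(C)C(C)(C)C | intermediate
25 | (2E,4E,6R,11S)-11-{[tert-butyl(dimethyl)silyl]oxy}-4,6-dimethyldodeca-2,4-dienoic acid | OC(=O)/C=C/C(C)=C/[C@H](C)CCCC[C@H](C)O[Si](C)(C)C(C)(C)C | intermediate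
26 | (2E,4E,6R,11S)-11-{[tert-butyl(dimethyl)silyl]oxy}-4,6-dimethyldodeca-2,4-dienoic 2,4,6-trichlorobenzoic anhydride | Clc1cc(Cl)c(C(=O)OC(=O)/C=C/C(C)=C/[C@H](C)CCCC[C@H](C)O[Si](C)(C)C(C)(C)C)c(Cl)c1 | intermediate
27 | tert-butyl (2E)-3-[(2S,3S)-3-{[(2E,4E,6R,11S)-11-{[tert-butyl(dimethyl)silyl]oxy}-4,6-dimethyldodeca-2,4-dienoyl]oxy}-6-oxo-3,6-dihydro-2H-pyran-2-yl]prop-2-enoate | CC(/C=C/C(=O)O[C@H]1C=CC(=O)O[C@H]1/C=C/C(=O)OC(C)(C)C)=C\[C@H](C)CCCC[C@H](C)O[Si](C)(C)C(C)(C)C | intermediate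
28 | (2E)-3-[(2S,3S)-3-{[(2E,4E,6R,11S)-11-hydroxy-4,6-dimethyldodeca-2,4-dienoyl]oxy}-6-oxo-3,6-dihydro-2H-pyran-2-yl]prop-2-enoic acid | CC(/C=C/C(=O)O[C@H]1C=CC(=O)O[C@H]1/C=C/C(=O)O)=C\[C@H](C)CCCC[C@H](C)O | target

**Totals**
Total step count: 17.
Longest linear sequence: 10 steps (steps 8–17, from 13); the core branch is 9 steps (steps 1–7, 16, 17).

**Steps most likely to fail, with fallbacks**

Step 1. The risk is insufficient catalyst-directed facial selectivity at C5 (the catalyst must override the substrate bias), together with competing hydrogenation or oligomerisation of acetylene. The fallback sets out from 1 and comes back at 3, building the same carbinol stepwise with a reagent-controlled reduction. Lithium (trimethylsilyl)acetylide (Me3SiC≡CH, n-BuLi, THF, −78 °C) is added to 1 to give 1-[(4S)-2,2-dimethyl-1,3-dioxolan-4-yl]-3-(trimethylsilyl)prop-2-yn-1-ol F1 as an epimer mixture. Dess–Martin oxidation gives the ynone 1-[(4S)-2,2-dimethyl-1,3-dioxolan-4-yl]-3-(trimethylsilyl)prop-2-yn-1-one F2. Noyori asymmetric transfer hydrogenation (RuCl[(R,R)-TsDPEN](p-cymene), i-PrOH; antipode chosen by the empirical ynone model) should give (1S)-1-[(4S)-2,2-dimethyl-1,3-dioxolan-4-yl]-3-(trimethylsilyl)prop-2-yn-1-ol F3. K2CO3/MeOH removes the silyl group to give (1S)-1-[(4S)-2,2-dimethyl-1,3-dioxolan-4-yl]prop-2-yn-1-ol F4. Sonogashira coupling with vinyl bromide (Pd(PPh3)4, CuI, i-Pr2NH) gives (1S)-1-[(4S)-2,2-dimethyl-1,3-dioxolan-4-yl]pent-4-en-2-yn-1-ol F5. Boland reduction (Zn activated with Cu(OAc)2 and AgNO3, MeOH/H2O) of the triple bond to the Z olefin then gives 3.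

Step 5. The risk is poor site selectivity of the osmylation among three olefins and over-oxidation of the remaining cis olefin. The fallback sets out from 4 and comes back at 11; it excises the terminal CH2 before the enoate and the free hydroxyl exist and closes the lactone before the arm is extended. Lemieux–Johnson cleavage of 4 (OsO4 cat., NaIO4, 2,6-lutidine, dioxane/H2O) gives (2Z,4S)-4-{[tert-butyl(dimethyl)silyl]oxy}-4-[(4S)-2,2-dimethyl-1,3-dioxolan-4-yl]but-2-enal F6. Pinnick oxidation (NaClO2, NaH2PO4, 2-methylbut-2-ene) gives (2Z,4S)-4-{[tert-butyl(dimethyl)silyl]oxy}-4-[(4S)-2,2-dimethyl-1,3-dioxolan-4-yl]but-2-enoic acid F7. Acetonide hydrolysis (CuCl2·2H2O, MeCN) with spontaneous lactonisation on O6 gives (5S,6S)-5-{[tert-butyl(dimethyl)silyl]oxy}-6-(hydroxymethyl)-5,6-dihydro-2H-pyran-2-one F8. Dess–Martin oxidation gives (2R,3S)-3-{[tert-butyl(dimethyl)silyl]oxy}-6-oxo-3,6-dihydro-2H-pyran-2-carbaldehyde F9, which is treated in the same flask with Ph3P=CHCO2tBu to give 11.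

Step 16. The risk is slow acylation of the hindered allylic alcohol by a deactivated dienoyl donor, leaving time for base-induced β-elimination across C5–C6 (towards a 2-pyranone), C6 epimerisation or ring contraction. The fallback sets out from 12 and comes back at 27; it builds C2′=C3′ on the core instead of activating the dienoic acid. DCC-mediated acylation of 12 with the small diethylphosphonoacetic acid (CH2Cl2, 0 °C) gives tert-butyl (2E)-3-[(2S,3S)-3-{[(diethoxyphosphoryl)acetyl]oxy}-6-oxo-3,6-dihydro-2H-pyran-2-yl]prop-2-enoate F10. Horner–Wadsworth–Emmons reaction with enal 23 under Masamune–Roush conditions (LiCl, i-Pr2NEt, MeCN) then gives 27; steps 14 and 15 are not needed on this path.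

**Further compounds**
F1 | step 1 | 1-[(4S)-2,2-dimethyl-1,3-dioxolan-4-yl]-3-(trimethylsilyl)prop-2-yn-1-ol (C1 epimers) | C[Si](C)(C)C#CC(O)[C@@H]1COC(C)(C)O1
F2 | step 1 | 1-[(4S)-2,2-dimethyl-1,3-dioxolan-4-yl]-3-(trimethylsilyl)prop-2-yn-1-one | C[Si](C)(C)C#CC(=O)[C@@H]1COC(C)(C)O1
F3 | step 1 | (1S)-1-[(4S)-2,2-dimethyl-1,3-dioxolan-4-yl]-3-(trimethylsilyl)prop-2-yn-1-ol | C[Si](C)(C)C#C[C@H](O)[C@@H]1COC(C)(C)O1
F4 | step 1 | (1S)-1-[(4S)-2,2-dimethyl-1,3-dioxolan-4-yl]prop-2-yn-1-ol | C#C[C@H](O)[C@@H]1COC(C)(C)O1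
F5 | step 1 | (1S)-1-[(4S)-2,2-dimethyl-1,3-dioxolan-4-yl]pent-4-en-2-yn-1-ol | C=CC#C[C@H](O)[C@@H]1COC(C)(C)O1
F6 | step 5 | (2Z,4S)-4-{[tert-butyl(dimethyl)silyl]oxy}-4-[(4S)-2,2-dimethyl-1,3-dioxolan-4-yl]but-2-enal | O=C/C=C\[C@H](O[Si](C)(C)C(C)(C)C)[C@@H]1COC(C)(C)O1
F7 | step 5 | (2Z,4S)-4-{[tert-butyl(dimethyl)silyl]oxy}-4-[(4S)-2,2-dimethyl-1,3-dioxolan-4-yl]but-2-enoic acid | OC(=O)/C=C\[C@H](O[Si](C)(C)C(C)(C)C)[C@@H]1COC(C)(C)O1
F8 | step 5 | (5S,6S)-5-{[tert-butyl(dimethyl)silyl]oxy}-6-(hydroxymethyl)-5,6-dihydro-2H-pyran-2-one | CC(C)(C)[Si](C)(C)O[C@H]1C=CC(=O)O[C@H]1CO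
F9 | step 5 | (2R,3S)-3-{[tert-butyl(dimethyl)silyl]oxy}-6-oxo-3,6-dihydro-2H-pyran-2-carbaldehyde | CC(C)(C)[Si](C)(C)O[C@H]1C=CC(=O)O[C@H]1C=O
F10 | step 16 | tert-butyl (2E)-3-[(2S,3S)-3-{[(diethoxyphosphoryl)acetyl]oxy}-6-oxo-3,6-dihydro-2H-pyran-2-yl]prop-2-enoate | CCOP(=O)(CC(=O)O[C@H]1C=CC(=O)O[C@H]1/C=C/C(=O)OC(C)(C)C)OCC
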